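The readings are simulated with made-up constants; scatter was added.

**The ratio.** Target over homo product at a run's last reading is my branch ratio (a selectivity factor): the starting material that went the partner route for each part that went to homo product. I read it from the east run, because its 17 °C is nearer oak's 20 °C than the south run's 9 °C and its equivalents match oak's. It comes to 2.05, a reading under a scatter of 2 percentage points.

| flask | starting material | partner | temperature | remark | time |
|---|---|---|---|---|---|
| south | 0.55 M | 0.70 equiv | 9 °C | run made earlier |  |
| east | 2.2 M | 0.70 equiv | 17 °C | run made earlier |  |
| south-east | 1.1 M | 1 equiv | 9 °C | run made earlier |  |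
| maple | 1.1 M | 0.700 equiv | 5 °C |  | 4.0 h |
| oak | 1.1 M | 0.700 equiv | 20 °C |  | 4.0 h |

south run (percent of the starting material charged)

| time / h | target / % | homo product / % |
|---|---|---|
| 0.833 | 0 | 2 |
| 1.50 | 8 | 2 |
| 2.50 | 11 | 8 |
| 3.00 | 14 | 8 |
| 4.00 | 21 | 15 |

east run (percent of the starting material charged)

| time / min | target / % | homo product / % |
|---|---|---|
| 12.0 | 7 | 3 |
| 20.0 | 6 | 4 |
| 30.0 | 12 | 1 |
| 60.0 | 32 | 13 |
| 120 | 43 | 21 |

south-east run (percent of the starting material charged)

| time / h | target / % | homo product / % |
|---|---|---|
| 0.833 | 11 | 2 |
| 1.50 | 12 | 3 |
| 2.50 | 28 | 9 |
| 3.00 | 29 | 11 |
| 4.00 | 41 | 16 |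

(each reading ± 2 percentage points)

- in percentages every species weighs as the starting material in it: one homo product counts as two
- the analysis behind the earlier runs scatters by 2 percentage points, standard deviation

- the flask with the highest share of target in all that became target or homo product or over-reaction product ("all alike" if they lie within 1.5 percentage points) (maple / oak / all alike)
- share of target in all that became target or homo product or over-reaction product, maple
- share of target in all that became target or homo product or over-reaction product, oak

**Oak's ledger.** I book oak's starting material in fractions of the charge and carry the ratio over unchanged. Of each unit that reacts, the partner route takes 0.672 and homo product takes 0.328. The partner charged is 0.700 of the starting material, more than that 0.672, so on this estimate the partner covers a fully reacted charge.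

**Last entry.** No run reads over-reaction product, and the east run leaves 36 points of its charge unread at 120 min. If that product grows from target, it moves units inside the partner route, so 67.2 % is my estimate of oak's share before that entry, and the entry lowers it. I can't size that entry from these readings. Maple at 5 °C is colder than oak at 20 °C, so I expect it to lose less target, and I pick maple.

**Forecast, result.** The forecast names maple, with 71 % for maple and 56 % for oak, on the ground that the east run “suggests homo formation has the higher activation energy”. The flask gives 68.6 % for maple and 40.7 % for oak, so maple leads.

    starting material → intermediate (k = 0.380 h⁻¹, Ea = 94.0 kJ mol⁻¹)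
    partner + intermediate → target (k = 0.210 L mol⁻¹ h⁻¹, Ea = 70.0 kJ mol⁻¹)
    2 intermediate → homo product (k = 0.0590 L mol⁻¹ h⁻¹, Ea = 62.0 kJ mol⁻¹)
    target → over-reaction product (k = 0.0230 h⁻¹, Ea = 92.0 kJ mol⁻¹)
    (constants at 5 °C)

**Books closed.** After 4.00 h, oak holds starting material 0 %, target 33.8 %, over-reaction product 20.7 %, homo product 28.5 % and intermediate 17.0 %. Its partner route, target plus over-reaction product, stands to homo product as 1.91, against my 2.05. Its share of target, 40.7 %, lies below my estimate before the last entry. The neighbour is oak with 0.28 M of starting material, a quarter of oak's, at the same equivalents of partner and the same time. It holds target 23.3 %, over-reaction product 11.0 %, homo product 20.3 % and intermediate 45.4 %. Its ratio is 1.69, and its share of target is 42.7 %.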